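Readings and results are simulated from invented constants; scatter was added.

Z cannot become X beyond what E pays for. In the dawn run, where G turns Z and E into X, the last reading is 33.4 % X, while E charged over Z charged is 34.0 %. The spring run reads 45.6 % against 46.9 %.

all flasks: G 3.1 mM

|  | Z | E | temperature | remark | time |
|---|---|---|---|---|---|
| midnight | 1.5 M | 0.37 M | −35 °C | run made earlier |  |
| dawn | 1.5 M | 0.51 M | −24 °C | run made earlier |  |
| winter | 1.5 M | 0.72 M | −35 °C | run made earlier |  |
| spring | 1.6 M | 0.75 M | −24 °C | run made earlier |  |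
| ash | 2.5 M | 0.400 M |  | at −20 °C throughout | 2.5 h |
| alder | 1.5 M | 0.750 M |  | at −20 °C until 80 min, from then on at −40 °C | 2.5 h |

- midnight (time / h: X / %, Z / %): 0.417: 5.1, 95.2; 0.833: 8.9, 91.4; 1.33: 12.0, 87.8; 3.00: 21.2, 79.2; 5.00: 22.3, 76.3
- dawn (time / h: X / %, Z / %): 0.500: 16.4, 82.8; 1.00: 25.9, 73.5; 1.50: 31.5, 69.5; 2.00: 32.8, 67.3; 2.50: 33.4, 66.0
- winter (time / h: X / %, Z / %): 0.417: 6.3, 93.7; 0.833: 12.4, 86.5; 1.33: 19.4, 80.0; 3.00: 34.8, 64.2; 5.00: 43.1, 56.4
- spring (time / h: X / %, Z / %): 0.200: 8.3, 90.9; 0.417: 16.3, 81.9; 0.667: 24.8, 75.3; 1.33: 38.4, 62.0; 2.50: 45.6, 54.9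

(standard deviation of a reading: 0.5 percentage points)



1. which one finishes higher in amount of X, in percent of the Z charged ("neither" within 2 percentage points) (ash / alder / neither)
2. amount of X at the end, in percent of the Z charged, ash
3. amount of X at the end, in percent of the Z charged, alder

For ash this ratio gives 16.0 %. For alder, the E charged divided by the Z charged, which we call the E ceiling 50.0 %, is the number we carry.

Dawn, colder than ash, had read past the figure of ash's ceiling by 0.500 h, with 16.4 %, so we put ash at its ceiling.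

Alder needs a reckoning, and spring has nearly its charge. Spring's gap to the ceiling falls from 8.5 percentage points at 1.33 h to 1.3 points at 2.50 h, which reads as a decay of 1.62 h⁻¹. At 0.417 h, spring read 16.3 % and winter 6.3 %, a factor of 2.59 between −35 °C and −24 °C. Taken as constant per degree, that makes −20 °C faster than spring by 1.41 and −40 °C slower by 3.99. So alder's 80 min counts as 1.88 h on spring's clock, leaving 7.37 % of the ceiling unfilled. The cold stretch shrinks that, and alder ends near 47.7 %.

The weak link is 1.3 points, read with a scatter of 0.5 points. Widening it by that much gives 1.34 h⁻¹ and 47.1 %, so for alder we commit to that span, above the 16.0 % we put on ash.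

The forecast says alder finishes higher, with ash at 15.9 % (15.2 % to 16.2 %) and alder at 47 % (44.5 % to 49 %), a little below our 47.7 %. It holds that in ash “E is consumed well within” the time.

The flasks give ash 16.0 % and alder 47.2 %, so alder finishes higher.

    Z + G ⇌ J (K = 0.250 M⁻¹, k = 49.0 M⁻¹ min⁻¹, Ea = 36.0 kJ mol⁻¹, ΔH = −33.0 kJ mol⁻¹)
    J → Q (k = 40.0 min⁻¹, Ea = 64.0 kJ mol⁻¹)
    E + Q → D (k = 20.0 M⁻¹ min⁻¹, Ea = 52.0 kJ mol⁻¹)
    D ⇌ G + X (K = 0.820 M, k = 370 min⁻¹, Ea = 58.0 kJ mol⁻¹, ΔH = −33.0 kJ mol⁻¹)
    (constants at −20 °C)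

E is the limiting reagent in ash, which ends with 0.019 % of its E and stands at its ceiling of 16.0 %. With E held at its charge, ash would reach 60.7 % because the wearing away of E is what holds it down. Alder ends below its E ceiling of 50.0 % with 5.6 % of its E left, and stands at 50.0 % after 25.0 h. A flask like alder but with 3.0 M of E has a ceiling of 200 %, beyond the Z charged, and gives 71.4 % with 64 % of its E left.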